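## Analysis of the target

Acredinone B (18) is an open array of four benzene rings with no ring fusion: rings A and D are 2,6-dimethoxyphenyl groups, each joined through a diaryl ketone to ring B or ring C, and rings B and C are joined by a CH2–C(=O) bridge. Ring B is numbered C1 (carries the aroyl carbon), C2 (OH), C3 (H), C4 (CH3), C5 (OCH3) and C6 (bridge CH2); ring C carries the same six substituents in the same order (C1′ to C6′), with C6′ bonded to the bridge carbonyl. The molecule has no stereocentre and no stereogenic double bond, so stereochemistry appears only in intermediates and has to be erased on the way. The sensitive sites are the two phenols para to a methoxy group, which strong oxidants turn into quinones, and the bridge, whose enolisable CH2 lies next to a ketone that sits ortho to the aroyl ketone on ring C, so that base can start an intramolecular aldol closure. The difficulty lies in two hexasubstituted benzene rings with five different substituents in a fixed order and in two benzophenones that each carry four ortho substituents. Rings B and C are constitutionally identical and the target departs from twofold symmetry only in the oxidation level of the two bridge carbons, so a symmetric (E)-stilbene that is hydrated at either alkene carbon leads to it. In each of these rings the C2 hydroxyl is para to the C5 methoxy with C3–H and C4–CH3 between them, which is the pattern produced when an alkenyl(methoxy)carbene, an alkyne and one carbonyl ligand are joined to a para-methoxyphenol.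

## Retrosynthetic reasoning

**18 to 17.** The three carbonyl groups of 18 are taken back together to the three secondary benzylic carbinols of 17. All three carbons are benzylic, so one neutral, heterogeneous oxidation can raise them in a single operation. Placing this last keeps the base-sensitive ortho-diacyl arrangement with its enolisable CH2 out of every earlier step. The hindered benzophenones are then formed by oxidation and not by acylation of a crowded arene.

**17 to 16.** The two benzhydrol O–H bonds of 17 are taken back to O–Si bonds in 16. The silyl groups are needed earlier as spectators of the ring-forming step. They are removed with fluoride while the molecule still has no ketone, so no hydroxy ketone that could close to a lactol is ever present.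

**16 to 14.** The C–O bond of the bridge carbinol in 16 is cut, which leads back to the symmetric (E)-stilbene 14. The two alkene carbons of 14 are constitutionally equivalent, so the hydration has no regiochemical question. A direct palladium-mediated oxidation of the alkene to the ketone would save one redox operation. It would, however, expose electron-rich free phenols and acid-labile, doubly benzylic silyl ethers to an electrophilic metal oxidant on an alkene screened by four ortho substituents. Hydroboration and oxidation is the milder, non-acidic choice, and the extra carbinol costs nothing because it is oxidised together with the other two.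

**14 to 7 and two molecules of 12.** Rings B and C are cut in the same way, each at C5–C6, C1–C2 and C2–C3. This returns the (E)-enediyne 7 and two molecules of the carbene complex 12. Each ring is assembled from three pieces: the two alkyne carbons (C1 and C6), the carbene carbon with its methoxy group and isopropenyl unit (C5, C4 with its methyl, C3), and one carbonyl ligand of 12 (C2 with the free hydroxyl). Six substituents per ring arrive in their final positions and the phenol is born unprotected. The forward reaction has to place the larger alkyne substituent next to the new hydroxyl in both rings. For that reason the aroyl carbons are carried as silyloxy carbinols: the branched sp3 group is clearly larger than the flat CH= substituent, and no carbonyl is conjugated to the triple bond to polarise it or make it a Michael acceptor.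

**7 to two molecules of 4 and 5.** The two C(sp)–C(sp2) bonds of 7 are cut, giving the terminal alkyne 4 (two molecules) and 5. Coupling the complete propargylic silyl ether onto the two-carbon linchpin avoids handling the parent hexenediyne and its dilithio derivative, and it makes 7 in the step just before it is used.

**4 to 3, then to 1 and 2.** The O–Si bond of 4 leads back to the propargylic alcohol 3. Its carbinol C–C(sp) bond is cut to the aldehyde 1 and the acetylide 2. This is a plain carbonyl addition that sets the future aroyl carbon and attaches ring A (and ring D) with all its substituents.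

**12 to 8 and 9.** The carbene complex 12 is cut at the carbene carbon–alkenyl bond and at the O–CH3 bond. The alkenyl metal derived from 8 adds to a carbonyl ligand of 9 and the resulting acyl metalate is O-methylated.

## Alternatives that were turned down

**Alternative 1:** Ring B alone is cut at C6–CH2 and C1–C(=O). In the forward direction the aryne A1 (3-(benzyloxy)-5-methylbenzyne) inserts into the C(=O)–CH2 bond of the β-keto ester A2 (methyl 3-(2,6-dimethoxyphenyl)-3-oxopropanoate) and gives the aryl acetate A3.
- **For:** The ortho pair of ring B, hindered diaryl ketone included, is set in one metal-free operation. The regiochemistry is governed electronically by the alkoxy group of A1 and is more predictable than a sterically governed step. The ester of A3 is a handle for the bridge.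
- **Against:** A3 has no oxygen at C5, which would have to be introduced later at a position flanked by the methyl group and the acetic ester, over several steps. The acyl transfer requires an aryl anion to attack a ketone shielded by two ortho methoxy groups. Only ring B is served, so ring C needs a separate synthesis and then a ketone-forming union at a hexasubstituted arene.
- **Comparison:** Alternative 1 is stronger on inherent regiocontrol and on avoiding stoichiometric chromium. The chosen route offers in its place both rings complete, with the C5 methoxy and the free C2 hydroxyl in position, from one flask, and it uses the identity of rings B and C, which alternative 1 ignores.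

**Alternative 2:** The ring A–C(=O) and ring D–C(=O) bonds are cut. Two molecules of the aryne A4 (3-methoxybenzyne), generated with CsF, insert into the two carboxylic acid C–O bonds of the symmetric stilbene diacid A5 and give the bis(2-hydroxy-6-methoxyphenyl) ketone A6.
- **For:** It is two-directional and uses the same hidden symmetry. It forms the most hindered bonds of the target without any redox adjustment at the aroyl carbons, and the aryne component is simple. On the oxidation level of the aroyl carbons it is stronger than the chosen route, which must oxidise two benzhydrols at the end.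
- **Against:** A5 already contains both hexasubstituted rings, so the main difficulty of the target is moved into the starting material and not solved. After O-arylation the aryl anion must attack a carboxyl carbon flanked by two ortho substituents, and simple aryl ester formation is the likely competitor, twice. The new phenols of A6 still need methylation, the protecting groups need removal, and the alkene still has to be hydrated.
- **Comparison:** The chosen route builds rings B and C from acyclic pieces in its key step. This is worth more in step economy than the redox advantage of alternative 2.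

**Alternative 3:** The two aryl–C(sp) bonds at C6 and C6′ are cut. Two molecules of the 2-aroyl aryl bromide A7 couple with acetylene A8 under PdCl2(PPh3)2/CuI catalysis and give the symmetric tolane A9, whose hydration at either alkyne carbon gives the bridge.
- **For:** The endgame is stronger than that of the chosen route. Hydration of a symmetric diaryl alkyne gives the ketone directly, both aroyl ketones are already present, and no stoichiometric metal is used.
- **Against:** A7 is a hexasubstituted arene that already contains the hindered benzophenone, so a long, regiocontrolled linear sequence is needed before the key step. The C–Br bond of A7 lies between a methoxy and an aroyl group, and coupling it twice onto A8 should be slow and prone to stopping at the mono-adduct. The ortho carbonyl groups can take part in the alkyne activation and divert it to oxygen heterocycles.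
- **Comparison:** The chosen route gives up the cleaner endgame of alternative 3 and in return constructs the crowded rings instead of decorating them. It reaches the symmetric intermediate 14 in four steps from commercial materials.

Key step: step 5

Assumption: the carbinol centres of 3 to 17 are carried as stereoisomer mixtures (racemic 3 and 4; rac and meso forms from 7 on), because every one of them ends as a carbonyl carbon; they are drawn without stereodescriptors.

## Route

Step 1
Reactants: 1 2,6-dimethoxybenzaldehyde; 2 ethynylmagnesium bromide
Product: 3 1-(2,6-dimethoxyphenyl)prop-2-yn-1-ol (racemic)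
Conditions: 2 (1.3 equiv), THF, 0 °C → rt; then H2O
Reagents that add atoms: none
Why: Grignard addition of an acetylide to an aldehyde; the two ortho methoxy groups slow but do not block attack at the formyl carbon, and the new carbinol centre is formed racemic, which is of no consequence because it is oxidised in step 8.

Step 2
Reactants: 3 1-(2,6-dimethoxyphenyl)prop-2-yn-1-ol
Product: 4 tert-butyl{[1-(2,6-dimethoxyphenyl)prop-2-yn-1-yl]oxy}dimethylsilane (racemic)
Conditions: TBSCl (1.5 equiv), imidazole (3 equiv), DMF, rt → 40 °C
Reagents that add atoms: tert-butyldimethylsilyl chloride, CC(C)(C)[Si](C)(C)Cl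
Why: Standard imidazole-promoted silylation of a secondary alcohol; basic conditions avoid ionisation of the electron-rich propargylic benzylic C–O bond, and the bulky silyl ether later enlarges the alkyne substituent that has to end next to the new hydroxyl.

Step 3
Reactants: 4 tert-butyl{[1-(2,6-dimethoxyphenyl)prop-2-yn-1-yl]oxy}dimethylsilane (2.3 equiv); 5 (E)-1,2-dichloroethene
Product: 7 (4E)-1,8-bis(2,6-dimethoxyphenyl)-1,8-bis(tert-butyldimethylsilyloxy)oct-4-ene-2,6-diyne, via mono-coupled chloroenyne 6 (not isolated)
Conditions: Pd(PPh3)4 (5 mol %), CuI (10 mol %), n-BuNH2, toluene, rt, Ar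
Reagents that add atoms: none
Why: Two-fold Sonogashira coupling with retention of the E geometry; oxidative addition of zerovalent palladium into the first C–Cl bond of 5 is the slow event, and the chloroenyne 6 is activated by conjugation and couples faster, so the reaction should run through to the bis-adduct.

Step 4
Reactants: 8 2-bromopropene; 9 Cr(CO)6 (zerovalent chromium)
Product: 12 pentacarbonyl[methoxy(prop-1-en-2-yl)carbene]chromium (zerovalent chromium), via prop-1-en-2-yllithium 10 (not isolated), via lithium acylchromate 11 (not isolated)
Conditions: t-BuLi (2 equiv), Et2O, −78 °C; 9, Et2O, 0 °C → rt; MeOTf, CH2Cl2, 0 °C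
Reagents that add atoms: methyl trifluoromethanesulfonate, COS(=O)(=O)C(F)(F)F
Why: Fischer carbene synthesis: bromine–lithium exchange gives the alkenyllithium, which adds to a carbonyl ligand of Cr(CO)6, and the hard acyl oxygen of the chromate is methylated by the triflate; the complex should be used freshly prepared.

Step 5
Reactants: 7 (4E)-1,8-bis(2,6-dimethoxyphenyl)-1,8-bis(tert-butyldimethylsilyloxy)oct-4-ene-2,6-diyne; 12 pentacarbonyl[methoxy(prop-1-en-2-yl)carbene]chromium (3 equiv)
Product: 14 (E)-1,2-bis{2-[(tert-butyldimethylsilyloxy)(2,6-dimethoxyphenyl)methyl]-3-hydroxy-6-methoxy-5-methylphenyl}ethene, via bis(tricarbonylchromium) arene complex 13 (not isolated)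
Conditions: THF (0.05 M), 50 °C, Ar; then air, Et2O, ambient light, rt
Reagents that add atoms: none
Why: Dötz benzannulation, run in two directions on one diyne. Thermal loss of one CO from 12 opens a site for the alkyne, which inserts into the Cr=C bond so that the alkyne carbon bearing the CH=CH link bonds to the methoxy-bearing carbene carbon (C5–C6) and the alkyne carbon bearing the silyloxy(aryl)methyl group becomes the new carbene carbon; CO insertion there (C1–C2) gives a chromium-bound dienylketene. Each ring then closes by a thermal six-electron electrocyclisation of this dienylketene between the ketene carbon and the isopropenyl CH2 (C2–C3), and the cyclohexadienone tautomerises to the phenol, which stays η6-bound to Cr(CO)3 in 13 until air strips the metal. The closest known reaction type is the benzannulation of alkenyl(alkoxy)carbene complexes of zerovalent chromium with internal alkynes, including two-fold versions on diynes. No stereocentre is formed: the carbinol centres are untouched, the E-alkene is a spectator, and the planar chirality of the arene–Cr(CO)3 units vanishes on demetalation. The step needs regioselectivity in both rings (larger alkyne substituent next to the new hydroxyl) and chemoselectivity for the phenol over cyclobutenone or five-ring products. The first is secured by the size difference between the branched sp3 carbon carrying OTBS and a di-ortho-substituted aryl group and the flat sp2 CH= substituent, with no carbonyl conjugated to the alkyne to oppose it; the second is secured by the alkenyl carbene and the coordinating solvent THF, which favour CO insertion and six-ring closure.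

Step 6
Reactants: 14 (E)-1,2-bis{2-[(tert-butyldimethylsilyloxy)(2,6-dimethoxyphenyl)methyl]-3-hydroxy-6-methoxy-5-methylphenyl}ethene
Product: 16 1,2-bis{2-[(tert-butyldimethylsilyloxy)(2,6-dimethoxyphenyl)methyl]-3-hydroxy-6-methoxy-5-methylphenyl}ethan-1-ol, via benzylic alkylborane 15 (not isolated)
Conditions: BH3·THF (5 equiv), THF, 0 → 45 °C; then 30 % H2O2, 3 M NaOH, 0 °C → rt
Reagents that add atoms: hydrogen peroxide, OO
Why: Hydroboration of the stilbene and stereoretentive oxidation of the C–B bond; the two alkene carbons are constitutionally equivalent, so either mode of addition gives the same alcohol, and the new carbinol centre is uncontrolled because it is oxidised in step 8. Excess borane is used because the two phenols consume hydride and are released again on work-up.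

Step 7
Reactants: 16 1,2-bis{2-[(tert-butyldimethylsilyloxy)(2,6-dimethoxyphenyl)methyl]-3-hydroxy-6-methoxy-5-methylphenyl}ethan-1-ol
Product: 17 1,2-bis{3-hydroxy-2-[hydroxy(2,6-dimethoxyphenyl)methyl]-6-methoxy-5-methylphenyl}ethan-1-ol
Conditions: TBAF (4 equiv), THF, 0 °C → rt; then H2O
Reagents that add atoms: none
Why: Fluoride cleavage of the two Si–O bonds, driven by the Si–F bond strength; the basic, non-acidic medium avoids ionisation of the electron-rich benzhydryl C–O bonds, and no ketone is present that could be enolised or close to a lactol.

Step 8
Reactants: 17 1,2-bis{3-hydroxy-2-[hydroxy(2,6-dimethoxyphenyl)methyl]-6-methoxy-5-methylphenyl}ethan-1-ol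
Product: 18 acredinone B, 1,2-bis[2-(2,6-dimethoxybenzoyl)-3-hydroxy-6-methoxy-5-methylphenyl]ethan-1-one
Conditions: activated MnO2 (excess), CH2Cl2, 4 Å MS, rt
Reagents that add atoms: none
Why: Heterogeneous MnO2 oxidation of benzylic alcohols; all three carbinols are benzylic and are raised to ketones in one operation under neutral conditions that spare the para-methoxyphenols and do not enolise the new CH2–C(=O) unit. Each new diaryl ketone hydrogen-bonds to its ortho phenol, which lowers the oxidisability of that phenol as the reaction proceeds.

## Compound list

1 | 2,6-dimethoxybenzaldehyde | COc1cccc(OC)c1C=O | starting material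
2 | ethynylmagnesium bromide | C#C[Mg]Br | starting material
3 | 1-(2,6-dimethoxyphenyl)prop-2-yn-1-ol (racemic) | COc1cccc(OC)c1C(O)C#C | intermediate
4 | tert-butyl{[1-(2,6-dimethoxyphenyl)prop-2-yn-1-yl]oxy}dimethylsilane (racemic) | COc1cccc(OC)c1C(O[Si](C)(C)C(C)(C)C)C#C | intermediate
5 | (E)-1,2-dichloroethene | Cl/C=C/Cl | starting material
6 | tert-butyl{[(4E)-5-chloro-1-(2,6-dimethoxyphenyl)pent-4-en-2-yn-1-yl]oxy}dimethylsilane | COc1cccc(OC)c1C(O[Si](C)(C)C(C)(C)C)C#C/C=C/Cl | intermediate (not isolated)
7 | (4E)-1,8-bis(2,6-dimethoxyphenyl)-1,8-bis(tert-butyldimethylsilyloxy)oct-4-ene-2,6-diyne | COc1cccc(OC)c1C(O[Si](C)(C)C(C)(C)C)C#C/C=C/C#CC(O[Si](C)(C)C(C)(C)C)c1c(OC)cccc1OC | intermediate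
8 | 2-bromopropene | CC(Br)=C | starting material
9 | hexacarbonylchromium, Cr(CO)6 (zerovalent chromium) | O=C=[Cr](=C=O)(=C=O)(=C=O)(=C=O)=C=O | starting material
10 | prop-1-en-2-yllithium | [Li]C(C)=C | intermediate (not isolated)
11 | lithium pentacarbonyl(2-methylprop-2-enoyl)chromate (zerovalent chromium) | [Li+].[O-]C(C(C)=C)=[Cr](=C=O)(=C=O)(=C=O)(=C=O)=C=O | intermediate (not isolated)
12 | pentacarbonyl[methoxy(prop-1-en-2-yl)carbene]chromium (zerovalent chromium) | COC(C(C)=C)=[Cr](=C=O)(=C=O)(=C=O)(=C=O)=C=O | intermediate
13 | bis(tricarbonylchromium) complex of 14, one Cr(CO)3 η6-bound to each new ring (zerovalent chromium; hapto bonds not drawn) | COc1cccc(OC)c1C(O[Si](C)(C)C(C)(C)C)c1c(O)cc(C)c(OC)c1/C=C/c1c(OC)c(C)cc(O)c1C(O[Si](C)(C)C(C)(C)C)c1c(OC)cccc1OC.O=C=[Cr](=C=O)=C=O.O=C=[Cr](=C=O)=C=O | intermediate (not isolated)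
14 | (E)-1,2-bis{2-[(tert-butyldimethylsilyloxy)(2,6-dimethoxyphenyl)methyl]-3-hydroxy-6-methoxy-5-methylphenyl}ethene | COc1cccc(OC)c1C(O[Si](C)(C)C(C)(C)C)c1c(O)cc(C)c(OC)c1/C=C/c1c(OC)c(C)cc(O)c1C(O[Si](C)(C)C(C)(C)C)c1c(OC)cccc1OC | intermediate
15 | {1,2-bis{2-[(tert-butyldimethylsilyloxy)(2,6-dimethoxyphenyl)methyl]-3-hydroxy-6-methoxy-5-methylphenyl}ethyl}borane (drawn as the monoalkylborane with free phenols; in the flask the phenol oxygens are boron-bound) | COc1cccc(OC)c1C(O[Si](C)(C)C(C)(C)C)c1c(O)cc(C)c(OC)c1CC(B)c1c(OC)c(C)cc(O)c1C(O[Si](C)(C)C(C)(C)C)c1c(OC)cccc1OC | intermediate (not isolated)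
16 | 1,2-bis{2-[(tert-butyldimethylsilyloxy)(2,6-dimethoxyphenyl)methyl]-3-hydroxy-6-methoxy-5-methylphenyl}ethan-1-ol | COc1cccc(OC)c1C(O[Si](C)(C)C(C)(C)C)c1c(O)cc(C)c(OC)c1CC(O)c1c(OC)c(C)cc(O)c1C(O[Si](C)(C)C(C)(C)C)c1c(OC)cccc1OC | intermediate
17 | 1,2-bis{3-hydroxy-2-[hydroxy(2,6-dimethoxyphenyl)methyl]-6-methoxy-5-methylphenyl}ethan-1-ol | COc1cccc(OC)c1C(O)c1c(O)cc(C)c(OC)c1CC(O)c1c(OC)c(C)cc(O)c1C(O)c1c(OC)cccc1OC | intermediate
18 | acredinone B, 1,2-bis[2-(2,6-dimethoxybenzoyl)-3-hydroxy-6-methoxy-5-methylphenyl]ethan-1-one | COc1cccc(OC)c1C(=O)c1c(O)cc(C)c(OC)c1CC(=O)c1c(OC)c(C)cc(O)c1C(=O)c1c(OC)cccc1OC | target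

## Step count and least certain steps

Total step count: 8. Longest linear sequence: 7 steps (steps 1, 2, 3, 5, 6, 7, 8 from 2,6-dimethoxybenzaldehyde); step 4 is a one-step side branch.

**Step 5 (key step).** The most likely failure is that the second annulation stalls or leaves the phenol pathway, because the alkyne carbon that becomes C1 carries a very bulky group, so that a vinylketene complex or a cyclobutenone forms in place of the ring. A second failure is leakage of regiochemistry, which is multiplied because two rings have to form correctly in one flask. The fallback builds one ring at a time. It sets out from 4, 5 and 12 and comes back at 14. Coupling 4 with a five-fold excess of 5 (Pd(PPh3)4, CuI, n-BuNH2) stops at the chloroenyne 6, which is now isolated. Benzannulation of 6 with 12 (THF, 50 °C, then air) should give 2-[(tert-butyldimethylsilyloxy)(2,6-dimethoxyphenyl)methyl]-3-[(E)-2-chloroethenyl]-4-methoxy-5-methylphenol F1, from which a regioisomer can be removed before more material is committed. Sonogashira coupling of F1 with a second molecule of 4 (PdCl2(PhCN)2, CuI, piperidine, conditions suited to unactivated alkenyl chlorides) gives 2-[(tert-butyldimethylsilyloxy)(2,6-dimethoxyphenyl)methyl]-3-[(1E)-5-(tert-butyldimethylsilyloxy)-5-(2,6-dimethoxyphenyl)pent-1-en-3-yn-1-yl]-4-methoxy-5-methylphenol F2. A second benzannulation of F2 with 12 closes the other ring and delivers 14.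

**Step 6.** The most likely failure is slow or incomplete addition of borane to an alkene whose two faces are screened by four ortho substituents; prolonged heating then invites reductive loss of the benzhydryl C–O bonds. The fallback is a direct Wacker-type oxidation to the ketone level. It sets out from 14 and comes back at 18. PdCl2 (catalytic, divalent palladium) under O2 in aqueous N,N-dimethylacetamide at 80 °C, without copper, should convert 14 into 1,2-bis{2-[(tert-butyldimethylsilyloxy)(2,6-dimethoxyphenyl)methyl]-3-hydroxy-6-methoxy-5-methylphenyl}ethan-1-one F3. TBAF in THF then gives 1,2-bis{3-hydroxy-2-[hydroxy(2,6-dimethoxyphenyl)methyl]-6-methoxy-5-methylphenyl}ethan-1-one F4, and MnO2 in CH2Cl2 oxidises the two benzhydrols to give 18. This path is second choice because the electrophilic metal oxidant meets free electron-rich phenols and acid-labile silyl ethers, and because F4 is a hydroxy ketone that can close reversibly to lactols.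

**Step 8.** The most likely failures are incomplete oxidation of the twisted, crowded benzhydrols, oxidation of the free para-methoxyphenols to quinones, and acid-promoted cyclodehydration of the 1,4-diol unit of 17 on the oxide surface. The fallback caps the phenols so that a stronger homogeneous oxidant can be used. It sets out from 14 and comes back at 18. MOMCl and i-Pr2NEt in CH2Cl2 give (E)-1,2-bis{2-[(tert-butyldimethylsilyloxy)(2,6-dimethoxyphenyl)methyl]-6-methoxy-3-(methoxymethoxy)-5-methylphenyl}ethene F5. Hydroboration and oxidation as in step 6 give 1,2-bis{2-[(tert-butyldimethylsilyloxy)(2,6-dimethoxyphenyl)methyl]-6-methoxy-3-(methoxymethoxy)-5-methylphenyl}ethan-1-ol F6. TBAF gives 1,2-bis{2-[hydroxy(2,6-dimethoxyphenyl)methyl]-6-methoxy-3-(methoxymethoxy)-5-methylphenyl}ethan-1-ol F7. Dess–Martin periodinane buffered with NaHCO3 gives 1,2-bis[2-(2,6-dimethoxybenzoyl)-6-methoxy-3-(methoxymethoxy)-5-methylphenyl]ethan-1-one F8. Brief treatment of F8 with HCl in methanol removes the two acetals, which are activated by the ortho ketones, and gives 18.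

**Step 3.** The most likely failures are stalling at the mono-coupled stage 6 and copper-mediated oxidative dimerisation of the terminal alkyne 4 by traces of oxygen. The fallback reverses the order of bond formation. It sets out from 5 and 1 and comes back at 7. Two-fold Sonogashira coupling of 5 with commercial trimethylsilylacetylene gives (E)-1,6-bis(trimethylsilyl)hex-3-ene-1,5-diyne F9. MeLi·LiBr (2.2 equiv) in THF cleaves both C–Si bonds and gives dilithium (E)-hex-3-ene-1,5-diyne-1,6-diide F10 in solution, so the volatile free enediyne is never isolated. Addition of 1 gives (4E)-1,8-bis(2,6-dimethoxyphenyl)oct-4-ene-2,6-diyne-1,8-diol F11, and silylation with TBSCl and imidazole gives 7.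

## Further compounds

F1 | step 5 | 2-[(tert-butyldimethylsilyloxy)(2,6-dimethoxyphenyl)methyl]-3-[(E)-2-chloroethenyl]-4-methoxy-5-methylphenol | COc1cccc(OC)c1C(O[Si](C)(C)C(C)(C)C)c1c(O)cc(C)c(OC)c1/C=C/Cl
F2 | step 5 | 2-[(tert-butyldimethylsilyloxy)(2,6-dimethoxyphenyl)methyl]-3-[(1E)-5-(tert-butyldimethylsilyloxy)-5-(2,6-dimethoxyphenyl)pent-1-en-3-yn-1-yl]-4-methoxy-5-methylphenol | COc1cccc(OC)c1C(O[Si](C)(C)C(C)(C)C)c1c(O)cc(C)c(OC)c1/C=C/C#CC(O[Si](C)(C)C(C)(C)C)c1c(OC)cccc1OC
F3 | step 6 | 1,2-bis{2-[(tert-butyldimethylsilyloxy)(2,6-dimethoxyphenyl)methyl]-3-hydroxy-6-methoxy-5-methylphenyl}ethan-1-one | COc1cccc(OC)c1C(O[Si](C)(C)C(C)(C)C)c1c(O)cc(C)c(OC)c1CC(=O)c1c(OC)c(C)cc(O)c1C(O[Si](C)(C)C(C)(C)C)c1c(OC)cccc1OC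
F4 | step 6 | 1,2-bis{3-hydroxy-2-[hydroxy(2,6-dimethoxyphenyl)methyl]-6-methoxy-5-methylphenyl}ethan-1-one | COc1cccc(OC)c1C(O)c1c(O)cc(C)c(OC)c1CC(=O)c1c(OC)c(C)cc(O)c1C(O)c1c(OC)cccc1OC
F5 | step 8 | (E)-1,2-bis{2-[(tert-butyldimethylsilyloxy)(2,6-dimethoxyphenyl)methyl]-6-methoxy-3-(methoxymethoxy)-5-methylphenyl}ethene | COc1cccc(OC)c1C(O[Si](C)(C)C(C)(C)C)c1c(OCOC)cc(C)c(OC)c1/C=C/c1c(OC)c(C)cc(OCOC)c1C(O[Si](C)(C)C(C)(C)C)c1c(OC)cccc1OC
F6 | step 8 | 1,2-bis{2-[(tert-butyldimethylsilyloxy)(2,6-dimethoxyphenyl)methyl]-6-methoxy-3-(methoxymethoxy)-5-methylphenyl}ethan-1-ol | COc1cccc(OC)c1C(O[Si](C)(C)C(C)(C)C)c1c(OCOC)cc(C)c(OC)c1CC(O)c1c(OC)c(C)cc(OCOC)c1C(O[Si](C)(C)C(C)(C)C)c1c(OC)cccc1OC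
F7 | step 8 | 1,2-bis{2-[hydroxy(2,6-dimethoxyphenyl)methyl]-6-methoxy-3-(methoxymethoxy)-5-methylphenyl}ethan-1-ol | COc1cccc(OC)c1C(O)c1c(OCOC)cc(C)c(OC)c1CC(O)c1c(OC)c(C)cc(OCOC)c1C(O)c1c(OC)cccc1OC
F8 | step 8 | 1,2-bis[2-(2,6-dimethoxybenzoyl)-6-methoxy-3-(methoxymethoxy)-5-methylphenyl]ethan-1-one | COc1cccc(OC)c1C(=O)c1c(OCOC)cc(C)c(OC)c1CC(=O)c1c(OC)c(C)cc(OCOC)c1C(=O)c1c(OC)cccc1OC
F9 | step 3 | (E)-1,6-bis(trimethylsilyl)hex-3-ene-1,5-diyne | C[Si](C)(C)C#C/C=C/C#C[Si](C)(C)C
F10 | step 3 | dilithium (E)-hex-3-ene-1,5-diyne-1,6-diide | [Li]C#C/C=C/C#C[Li]
F11 | step 3 | (4E)-1,8-bis(2,6-dimethoxyphenyl)oct-4-ene-2,6-diyne-1,8-diol | COc1cccc(OC)c1C(O)C#C/C=C/C#CC(O)c1c(OC)cccc1OC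
A1 | alternative 1 | 3-(benzyloxy)-5-methylbenzyne | C1#CC(OCc2ccccc2)=CC(C)=C1
A2 | alternative 1 | methyl 3-(2,6-dimethoxyphenyl)-3-oxopropanoate | COC(=O)CC(=O)c1c(OC)cccc1OC
A3 | alternative 1 | methyl 2-[3-(benzyloxy)-2-(2,6-dimethoxybenzoyl)-5-methylphenyl]acetate | COC(=O)Cc1cc(C)cc(OCc2ccccc2)c1C(=O)c1c(OC)cccc1OC
A4 | alternative 2 | 3-methoxybenzyne | COC1=CC=CC#C1
A5 | alternative 2 | (E)-2,2′-(ethene-1,2-diyl)bis[3-methoxy-6-(methoxymethoxy)-4-methylbenzoic acid] | OC(=O)c1c(OCOC)cc(C)c(OC)c1/C=C/c1c(OC)c(C)cc(OCOC)c1C(O)=O
A6 | alternative 2 | (E)-1,2-bis[2-(2-hydroxy-6-methoxybenzoyl)-6-methoxy-3-(methoxymethoxy)-5-methylphenyl]ethene | COc1cccc(O)c1C(=O)c1c(OCOC)cc(C)c(OC)c1/C=C/c1c(OC)c(C)cc(OCOC)c1C(=O)c1c(O)cccc1OC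
A7 | alternative 3 | [2-bromo-3-methoxy-6-(methoxymethoxy)-4-methylphenyl](2,6-dimethoxyphenyl)methanone | COCOc1cc(C)c(OC)c(Br)c1C(=O)c1c(OC)cccc1OC
A8 | alternative 3 | acetylene | C#C
A9 | alternative 3 | 1,2-bis[2-(2,6-dimethoxybenzoyl)-6-methoxy-3-(methoxymethoxy)-5-methylphenyl]ethyne | COCOc1cc(C)c(OC)c(C#Cc2c(OC)c(C)cc(OCOC)c2C(=O)c2c(OC)cccc2OC)c1C(=O)c1c(OC)cccc1OC
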